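The benzofuran (O1, C2, C3, C3a, C4–C7, C7a) is disconnected at the C7–C7a bond, so the benzo ring is grown onto a finished 2,4-disubstituted furan. C7a is a furan α-carbon, and prenyl-bearing C7 lies α to the carbonyl of the C6 keto tautomer. These are two donor carbons that only oxidative coupling can unite. Anodic oxidation of a furan-tethered silyl enol ether makes this bond, closes the six-membered carbocycle and releases the C6 ketone in one operation. The precursor is a 5-aryl-3-furyl carbinol silyl ether whose chain ends in the C6=C7 trimethylsilyl enol ether. Its C4 silyloxy leaving group lets the ring aromatise by elimination, not dehydrogenation.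

Key step: step 10

Remark on the chemistry: the target has no stereocentre and, because the aryl ring is symmetric about its bond to C2, no stereogenic axis; it is achiral, no enantiomer has to be selected, and all chiral intermediates are carried as racemates.

Abbreviations: prenyl = 3-methylbut-2-en-1-yl; TBS = tert-butyldimethylsilyl; TMS = trimethylsilyl; Ar = 3,5-bis(TBS-oxy)-2,6-diprenylphenyl. Benzofuran numbering is used for the future ring atoms.

Step 1
Reactants: 1 5-bromoresorcinol; 2 3-chloro-3-methylbut-1-yne (2.4 equiv)
Product: 3 1-bromo-3,5-bis[(2-methylbut-3-yn-2-yl)oxy]benzene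
Conditions: CuCl2·2H2O (1 mol %), DBU (2.6 equiv), MeCN, 0 °C
Reagents that add atoms: none
Why: Copper-catalysed O-alkylation of phenols with a tertiary propargylic chloride is the standard entry to aryl 1,1-dimethylpropargyl ethers; both hydroxyl groups of the symmetric diol react alike and the aryl bromide is inert at 0 °C.

Step 2
Reactants: 3 1-bromo-3,5-bis[(2-methylbut-3-yn-2-yl)oxy]benzene
Product: 4 1-bromo-3,5-bis[(2-methylbut-3-en-2-yl)oxy]benzene
Conditions: H2 (1 atm), Lindlar catalyst, quinoline, EtOAc, rt
Reagents that add atoms: none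
Why: Lindlar semihydrogenation stops at the terminal alkenes, and the poisoned palladium leaves the aryl bromide and the tertiary allylic C–O bonds intact.

Step 3
Reactants: 4 1-bromo-3,5-bis[(2-methylbut-3-en-2-yl)oxy]benzene
Product: 6 5-bromo-4,6-diprenylbenzene-1,3-diol, via mono-rearranged phenol 5 (not isolated)
Conditions: PhNEt2, 130 °C, Ar
Reagents that add atoms: none
Why: Two successive aromatic Claisen rearrangements ([3,3] shift, then rearomatising tautomerisation) turn each 1,1-dimethylallyl ether into an ortho prenyl group, and the known meta-substituent effects cooperate in favour of C4 and C6, since a meta halogen draws the migrating group to the ortho carbon beside it while a meta oxygen donor sends it para to itself and away from C2; the basic solvent suppresses acid-induced ether cleavage and chroman formation.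

Step 4
Reactants: 6 5-bromo-4,6-diprenylbenzene-1,3-diol
Product: 7 1-bromo-3,5-bis(TBS-oxy)-2,6-diprenylbenzene (Ar–Br)
Conditions: TBSCl (2.5 equiv), imidazole, DMF, rt
Reagents that add atoms: tert-butyldimethylsilyl chloride, CC(C)(C)[Si](C)(C)Cl
Why: Standard imidazole-promoted silylation of phenols; the silyl ethers withstand the organometallic steps ahead and leave in a single fluoride operation at the end.

Step 5
Reactants: 8 furan-3-carbaldehyde
Product: 12 5-iodofuran-3-carbaldehyde, via lithium morpholino alkoxide 9 (not isolated), via C5-lithiated alkoxide 10 (not isolated), via C5-iodinated alkoxide 11 (not isolated)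
Conditions: morpholine, n-BuLi, THF, −78 °C, then 8; sec-BuLi, −78 °C; I2, THF, −78 °C to rt; H2O work-up (aq. Na2S2O3 wash)
Reagents that add atoms: iodine, II
Why: Lithium morpholide masks the aldehyde as a bulky, non-chelating α-amino alkoxide that shields C2, so sec-butyllithium metalates the remote α-carbon C5 (a known in-situ-protection lithiation of this aldehyde), iodine traps the carbanion and aqueous work-up releases the aldehyde.

Step 6
Reactants: 7 Ar–Br; 12 5-iodofuran-3-carbaldehyde
Product: 15 5-Ar-furan-3-carbaldehyde, via aryllithium 13 (not isolated), via arylzinc chloride 14 (not isolated)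
Conditions: n-BuLi, THF, −78 °C; ZnCl2, −78 °C to rt; 12, Pd2(dba)3 (2 mol %), SPhos (8 mol %), THF, rt to 50 °C
Reagents that add atoms: none
Why: Bromine–lithium exchange, transmetalation to zinc and Negishi coupling with a bulky biarylphosphine is established for di-ortho-substituted arylzinc reagents; two pre-functionalised partners fix the bond at furan C5 (a C–H arylation would have to tell C5 from C2), and the base- and fluoride-free medium spares the aldehyde, the aryl silyl ethers and the prenyl groups.

Step 7
Reactants: 15 5-Ar-furan-3-carbaldehyde; 16 methyl vinyl ketone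
Product: 18 rac-1-(5-Ar-furan-3-yl)-1-hydroxypent-4-en-3-one, via lithium dienolate 17 (not isolated)
Conditions: LDA, THF, −78 °C, then 16; 15, −78 °C; AcOH quench at −78 °C
Reagents that add atoms: none
Why: Kinetic deprotonation of methyl vinyl ketone at its methyl group gives the cross-conjugated lithium dienolate, which undergoes aldol addition to the non-enolisable aldehyde; the carbinol centre (future C4) is formed racemic, which is harmless because it is erased in step 11.

Step 8
Reactants: 18 rac-1-(5-Ar-furan-3-yl)-1-hydroxypent-4-en-3-one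
Product: 19 rac-1-(5-Ar-furan-3-yl)-1-(TBS-oxy)pent-4-en-3-one
Conditions: TBSOTf (1.1 equiv), 2,6-lutidine, CH2Cl2, −78 °C
Reagents that add atoms: tert-butyldimethylsilyl triflate, CC(C)(C)[Si](C)(C)OS(=O)(=O)C(F)(F)F
Why: A silyl triflate with a hindered, non-nucleophilic pyridine base silylates the secondary alcohol quickly at low temperature, which forestalls retro-aldol cleavage, dehydration, oxa-Michael closure and amine addition to the vinyl ketone.

Step 9
Reactants: 19 rac-1-(5-Ar-furan-3-yl)-1-(TBS-oxy)pent-4-en-3-one; 20 2-methylprop-1-enylmagnesium bromide (0.5 M in THF)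
Product: 21 rac-(3Z)-1-(5-Ar-furan-3-yl)-1-(TBS-oxy)-7-methyl-3-(TMS-oxy)octa-3,6-diene, the (Z)-TMS enol ether of the corresponding oct-6-en-3-one
Conditions: CuI·2LiCl (10 mol %), TMSCl (2 equiv), THF, −78 °C; Et3N, cold aq. NaHCO3; filtration through Et3N-deactivated silica
Reagents that add atoms: chlorotrimethylsilane, C[Si](C)(C)Cl
Why: Copper-catalysed, chlorosilane-accelerated conjugate addition of an alkenyl Grignard reagent to a vinyl ketone completes the prenyl group and traps the enolate where it is born, so the enol ether is regiospecifically C6=C7 (mainly Z from the s-cis enone, the geometry being of no consequence later) and no free enolate can equilibrate towards C5 and expel the C4 silyloxy group.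

Step 10
Reactants: 21 rac-(Z)-TMS enol ether
Product: 22 2-Ar-7-prenyl-4-(TBS-oxy)-5,7-dihydro-4H-1-benzofuran-6-one (racemic, mixture of C4/C7 diastereomers)
Conditions: undivided cell, reticulated vitreous carbon anode, Pt cathode, 0.1 M LiClO4, 2,6-lutidine (5 equiv), MeCN/i-PrOH 4:1, rt, potential held at the first oxidation wave of 21 (located by cyclic voltammetry), ca. 2.1 F/mol
Reagents that add atoms: none
Why: At the carbon anode one electron is taken from the most easily oxidised π system of 21, the trisubstituted silyl enol ether (which can exchange the hole with the neighbouring furan), the free furan α-carbon C7a then bonds to C7, the enol carbon remote from oxygen, and the siloxy-stabilised C6 radical is oxidised again, after which the silyl group passes to isopropanol to give the ketone, 2,6-lutidine removes the C7a proton to restore the furan and the protons end as hydrogen at the cathode. The closest known reaction type is the anodic coupling of conjugate-addition-derived silyl enol ethers with tethered furans, which gives six- and seven-membered annulated furans in the same buffered medium; there the enol double bond stays outside the new ring and the furan carries no aryl group, so closure with the double bond inside the ring and the 5-aryl furan are extensions that remain to be proven. The one ring formed (C3a–C4–C5–C6–C7–C7a) closes 6-endo-trig, an allowed mode that keeps the normal polarity of enol ether radical cations and parallels the oxidative radical closures of δ-aryl-β-dicarbonyl compounds to 2-tetralones, where the carbonyl also ends up inside the ring; attack by C3a would be a strained 5-endo spiro closure and the other furan α-carbon is blocked by the aryl group. C7 becomes a stereocentre without control relative to C4, which is acceptable because both centres are erased in step 11. The step needs electron removal from the enol ether/furan pair ahead of the three prenyl alkenes and the bis(silyloxy)arene: isolated trisubstituted alkenes are expected to oxidise at clearly higher potential, the arene is twisted out of conjugation with the furan by its two ortho prenyl groups and carries bulky silyloxy groups that are poorer donors than alkoxy groups, potential and charge are limited, and the intramolecular trap should drain the radical cation faster than alcohol capture or deprotonation.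

Step 11
Reactants: 22 2-Ar-7-prenyl-4-(TBS-oxy)-5,7-dihydro-4H-1-benzofuran-6-one
Product: 25 5-(6-hydroxy-7-prenyl-1-benzofuran-2-yl)-4,6-diprenylbenzene-1,3-diol (CNP0322812.0), via desilylated ketol 23 (not isolated), via 7H-dienone 24 (not isolated)
Conditions: TBAF (4 equiv), THF, 0 °C to rt, Ar; AcOH quench
Reagents that add atoms: none
Why: Fluoride cleaves the three silyl ethers, the basic medium dehydrates the β-hydroxy ketone by E1cB elimination and the 7H-dienone tautomerises irreversibly to the C6 phenol, so the benzo ring aromatises without oxidant or acid and the prenyl groups are untouched; any retro-aldol opening is reversible and drains into the same aromatic sink.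

Compound list
1 | 5-bromoresorcinol | Oc1cc(O)cc(Br)c1 | starting material
2 | 3-chloro-3-methylbut-1-yne | C#CC(C)(C)Cl | starting material
3 | 1-bromo-3,5-bis[(2-methylbut-3-yn-2-yl)oxy]benzene | C#CC(C)(C)Oc1cc(Br)cc(OC(C)(C)C#C)c1 | intermediate
4 | 1-bromo-3,5-bis[(2-methylbut-3-en-2-yl)oxy]benzene | C=CC(C)(C)Oc1cc(Br)cc(OC(C)(C)C=C)c1 | intermediate
5 | 3-bromo-5-[(2-methylbut-3-en-2-yl)oxy]-2-prenylphenol (formed in the flask) | CC(C)=CCc1c(O)cc(OC(C)(C)C=C)cc1Br | intermediate
6 | 5-bromo-4,6-diprenylbenzene-1,3-diol | CC(C)=CCc1c(O)cc(O)c(CC=C(C)C)c1Br | intermediate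
7 | 1-bromo-3,5-bis(TBS-oxy)-2,6-diprenylbenzene | CC(C)=CCc1c(O[Si](C)(C)C(C)(C)C)cc(O[Si](C)(C)C(C)(C)C)c(CC=C(C)C)c1Br | intermediate
8 | furan-3-carbaldehyde | O=Cc1ccoc1 | starting material
9 | lithium (furan-3-yl)(morpholin-4-yl)methoxide (formed in the flask) | [Li+].[O-]C(N1CCOCC1)c1ccoc1 | intermediate
10 | lithium (5-lithiofuran-3-yl)(morpholin-4-yl)methoxide (formed in the flask) | [Li+].[O-]C(N1CCOCC1)c1coc([Li])c1 | intermediate
11 | lithium (5-iodofuran-3-yl)(morpholin-4-yl)methoxide (formed in the flask) | [Li+].[O-]C(N1CCOCC1)c1coc(I)c1 | intermediate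
12 | 5-iodofuran-3-carbaldehyde | O=Cc1coc(I)c1 | intermediate
13 | 3,5-bis(TBS-oxy)-2,6-diprenylphenyllithium (formed in the flask) | CC(C)=CCc1c(O[Si](C)(C)C(C)(C)C)cc(O[Si](C)(C)C(C)(C)C)c(CC=C(C)C)c1[Li] | intermediate
14 | 3,5-bis(TBS-oxy)-2,6-diprenylphenylzinc chloride (formed in the flask) | CC(C)=CCc1c(O[Si](C)(C)C(C)(C)C)cc(O[Si](C)(C)C(C)(C)C)c(CC=C(C)C)c1[Zn]Cl | intermediate
15 | 5-[3,5-bis(TBS-oxy)-2,6-diprenylphenyl]furan-3-carbaldehyde | O=Cc1coc(c1)-c1c(CC=C(C)C)c(O[Si](C)(C)C(C)(C)C)cc(O[Si](C)(C)C(C)(C)C)c1CC=C(C)C | intermediate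
16 | methyl vinyl ketone | CC(=O)C=C | starting material
17 | lithium buta-1,3-dien-2-olate (formed in the flask) | [Li+].[O-]C(=C)C=C | intermediate
18 | rac-1-(5-Ar-furan-3-yl)-1-hydroxypent-4-en-3-one | C=CC(=O)CC(O)c1coc(c1)-c1c(CC=C(C)C)c(O[Si](C)(C)C(C)(C)C)cc(O[Si](C)(C)C(C)(C)C)c1CC=C(C)C | intermediate
19 | rac-1-(5-Ar-furan-3-yl)-1-(TBS-oxy)pent-4-en-3-one | C=CC(=O)CC(O[Si](C)(C)C(C)(C)C)c1coc(c1)-c1c(CC=C(C)C)c(O[Si](C)(C)C(C)(C)C)cc(O[Si](C)(C)C(C)(C)C)c1CC=C(C)C | intermediate
20 | 2-methylprop-1-enylmagnesium bromide | CC(C)=C[Mg]Br | starting material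
21 | rac-(3Z)-1-(5-Ar-furan-3-yl)-1-(TBS-oxy)-7-methyl-3-(TMS-oxy)octa-3,6-diene | CC(C)=CC/C=C(/CC(O[Si](C)(C)C(C)(C)C)c1coc(c1)-c1c(CC=C(C)C)c(O[Si](C)(C)C(C)(C)C)cc(O[Si](C)(C)C(C)(C)C)c1CC=C(C)C)O[Si](C)(C)C | intermediate
22 | 2-Ar-7-prenyl-4-(TBS-oxy)-5,7-dihydro-4H-1-benzofuran-6-one (racemic diastereomer mixture) | O=C1CC(O[Si](C)(C)C(C)(C)C)c2cc(oc2C1CC=C(C)C)-c1c(CC=C(C)C)c(O[Si](C)(C)C(C)(C)C)cc(O[Si](C)(C)C(C)(C)C)c1CC=C(C)C | intermediate
23 | 2-(3,5-dihydroxy-2,6-diprenylphenyl)-4-hydroxy-7-prenyl-5,7-dihydro-4H-1-benzofuran-6-one (formed in the flask) | O=C1CC(O)c2cc(oc2C1CC=C(C)C)-c1c(CC=C(C)C)c(O)cc(O)c1CC=C(C)C | intermediate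
24 | 2-(3,5-dihydroxy-2,6-diprenylphenyl)-7-prenyl-7H-1-benzofuran-6-one (formed in the flask) | O=C1C=Cc2cc(oc2C1CC=C(C)C)-c1c(CC=C(C)C)c(O)cc(O)c1CC=C(C)C | intermediate
25 | 5-(6-hydroxy-7-prenyl-1-benzofuran-2-yl)-4,6-diprenylbenzene-1,3-diol (achiral) | CC(C)=CCc1c(O)cc(O)c(CC=C(C)C)c1-c1cc2ccc(O)c(CC=C(C)C)c2o1 | target

Total step count: 11. Longest linear sequence: 10 (steps 1–4 and 6–11); step 5 is a one-step side branch.

Steps most likely to fail

1. Step 10.
- **What may go wrong:**
  - Electron removal or follow-up reaction may occur at the wrong site, namely the arene, a prenyl double bond or the doubly activated ArCH2 protons.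
  - The trimethylsilyl enol ether may solvolyse before it is oxidised.
  - The endo closure may be too slow to outrun capture of the radical cation by the alcohol.
- **Fallback:** the same bond is made by a redox-neutral cross-coupling instead of an oxidative coupling. It sets out from 19.
  - NBS (1.0 equiv, DMF, −20 °C, dark) should brominate the only free furan α-carbon to give the 2-bromofuran enone F1.
  - Copper-catalysed addition of 20 with TMSCl, as in step 9, should give the bromo silyl enol ether F2.
  - Palladium-catalysed intramolecular α-arylation of the silyl enol ether through its tin enolate (Pd2(dba)3, P(t-Bu)3, Bu3SnF, toluene, 80 °C) is a known regiocontrolled reaction of trimethylsilyl enol ethers with aryl bromides. It joins C7 to C7a and comes back to the route at 22.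

2. Step 3.
- **What may go wrong:**
  - Part of the allyl migration may go to C2 between the two oxygens.
  - The tertiary allyl ethers may fragment thermally before they rearrange.
- **Fallback:** the regiochemistry is set by electrophilic halogenation and the prenyl groups come from cross-coupling. It sets out from 1.
  - NIS (2 equiv, cat. TsOH, MeCN, 0 °C) should iodinate para to each hydroxyl group to give 5-bromo-4,6-diiodobenzene-1,3-diol F3.
  - TBSCl and imidazole in DMF should give its bis(TBS) ether F4.
  - A double Stille coupling with tributyl(3-methylbut-2-enyl)stannane (PdCl2(dppf), DMF, 70 °C) should react at the two C–I bonds in preference to the flanked C–Br bond. It comes back to the route at 7.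

3. Step 7.
- **What may go wrong:**
  - The dienolate may add to unreacted methyl vinyl ketone (anionic oligomerisation) before it meets the aldehyde.
  - Retro-aldol cleavage or oxa-Michael closure may occur during work-up.
- **Fallback:** the vinyl ketone is built by acyl substitution, without a methyl vinyl ketone enolate. It sets out from 15.
  - The lithium enolate of N-methoxy-N-methylacetamide (LDA, THF, −78 °C) should add to the aldehyde to give the β-hydroxy Weinreb amide F5.
  - TBSOTf and 2,6-lutidine should give its TBS ether F6.
  - Vinylmagnesium bromide (THF, 0 °C, inverse quench into cold aq. NH4Cl) should stop at the ketone stage through the chelated adduct. It comes back to the route at 19.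

Further compounds
F1 | step 10 | rac-1-(5-Ar-2-bromofuran-3-yl)-1-(TBS-oxy)pent-4-en-3-one | C=CC(=O)CC(O[Si](C)(C)C(C)(C)C)c1cc(oc1Br)-c1c(CC=C(C)C)c(O[Si](C)(C)C(C)(C)C)cc(O[Si](C)(C)C(C)(C)C)c1CC=C(C)C
F2 | step 10 | rac-(3Z)-1-(5-Ar-2-bromofuran-3-yl)-1-(TBS-oxy)-7-methyl-3-(TMS-oxy)octa-3,6-diene | CC(C)=CC/C=C(/CC(O[Si](C)(C)C(C)(C)C)c1cc(oc1Br)-c1c(CC=C(C)C)c(O[Si](C)(C)C(C)(C)C)cc(O[Si](C)(C)C(C)(C)C)c1CC=C(C)C)O[Si](C)(C)C
F3 | step 3 | 5-bromo-4,6-diiodobenzene-1,3-diol | Oc1cc(O)c(I)c(Br)c1I
F4 | step 3 | 3-bromo-1,5-bis(TBS-oxy)-2,4-diiodobenzene | CC(C)(C)[Si](C)(C)Oc1cc(O[Si](C)(C)C(C)(C)C)c(I)c(Br)c1I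
F5 | step 7 | rac-3-(5-Ar-furan-3-yl)-3-hydroxy-N-methoxy-N-methylpropanamide | CON(C)C(=O)CC(O)c1coc(c1)-c1c(CC=C(C)C)c(O[Si](C)(C)C(C)(C)C)cc(O[Si](C)(C)C(C)(C)C)c1CC=C(C)C
F6 | step 7 | rac-3-(5-Ar-furan-3-yl)-3-(TBS-oxy)-N-methoxy-N-methylpropanamide | CON(C)C(=O)CC(O[Si](C)(C)C(C)(C)C)c1coc(c1)-c1c(CC=C(C)C)c(O[Si](C)(C)C(C)(C)C)cc(O[Si](C)(C)C(C)(C)C)c1CC=C(C)C
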